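The route rests on cutting the aryl ether bond O1–C7a of the dihydrofuran ring. In the benzene ring the C5 acetyl group sits para to C7a and ortho to C6, so a 2,4-difluoroacetophenone is a latent 2,4-dioxygenated acetophenone. In one operation the C2 alkoxide of an open-chain anti-diol closes the five-membered ring by 5-exo SNAr at C7a, and a 4-methoxybenzyl alkoxide then displaces the C6 fluoride. The precursor is (1S,2R)-1-(5-acetyl-2,4-difluorophenyl)-3-methylbut-3-ene-1,2-diol, whose two stereocentres come from a Shi epoxidation, a Payne rearrangement and an epoxide-to-allylic-alcohol isomerisation. Acylation at O3 and removal of the benzyl ether finish the synthesis.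

Key step: step 5

Remarks: the locants O1, C2, C3, C3a, C4–C7, C7a of the 2,3-dihydrobenzofuran are also used for the corresponding atoms of the open-chain precursors. The target is the trans-(2R,3S) isomer with a (Z)-configured side-chain alkene. Compound 1, the L-fructose-derived Shi ketone and [Cp*RuCl]4 are assumed to be catalogue items.

Step 1
Reactants: 1 1-(5-bromo-2,4-difluorophenyl)ethan-1-one; 2 2-methylbut-3-en-2-ol
Product: 3 (E)-1-[2,4-difluoro-5-(3-hydroxy-3-methylbut-1-en-1-yl)phenyl]ethan-1-one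
Conditions: Pd(OAc)2 (2 mol%), P(o-tol)3 (4 mol%), Et3N, MeCN, 80 °C
Reagents that add atoms: none
Why: Mizoroki–Heck reaction: oxidative addition of the electron-poor aryl bromide to zerovalent palladium, insertion at the unsubstituted alkene terminus and syn β-hydride elimination should give the (E)-styrene, and because the carbinol carbon carries no hydrogen the alkene cannot migrate to a ketone.

Step 2
Reactants: 3 (E)-1-[2,4-difluoro-5-(3-hydroxy-3-methylbut-1-en-1-yl)phenyl]ethan-1-one
Product: 4 1-{2,4-difluoro-5-[(2S,3R)-3-(2-hydroxypropan-2-yl)oxiran-2-yl]phenyl}ethan-1-one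
Conditions: L-fructose-derived Shi ketone (1,2:4,5-di-O-isopropylidene-β-L-erythro-2,3-hexodiulo-2,6-pyranose, 30 mol%), Oxone (2KHSO5·KHSO4·K2SO4), K2CO3, Bu4NHSO4, MeCN–CH2(OMe)2/aqueous Na2B4O7 buffer (pH 10.5), 0 °C
Reagents that add atoms: potassium peroxymonosulfate (active component of Oxone), [K+].[O-]S(=O)(=O)OO
Why: Shi epoxidation of a trans-disubstituted styrenyl alkene by the chiral dioxirane (spiro transition state) sets both stereocentres under catalyst control; the D-fructose-derived ketone gives (R,R)-epoxides from trans-β-methylstyrene-type alkenes, so its enantiomer is used to reach the mirror-image facial sense required here.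

Step 3
Reactants: 4 1-{2,4-difluoro-5-[(2S,3R)-3-(2-hydroxypropan-2-yl)oxiran-2-yl]phenyl}ethan-1-one
Product: 5 1-{5-[(S)-[(2S)-3,3-dimethyloxiran-2-yl](hydroxy)methyl]-2,4-difluorophenyl}ethan-1-one
Conditions: NaH (1.1 equiv), THF, 0 °C to rt; aqueous NH4Cl
Reagents that add atoms: none
Why: Payne rearrangement: the tertiary alkoxide opens the oxirane at the future C2 by 3-exo-tet SN2 with inversion, giving the more substituted oxirane and the more stable secondary benzylic alkoxide; the future C3 is untouched, so the anti relationship of the two oxygens is fixed stereospecifically.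

Step 4
Reactants: 5 1-{5-[(S)-[(2S)-3,3-dimethyloxiran-2-yl](hydroxy)methyl]-2,4-difluorophenyl}ethan-1-one
Product: 6 1-{5-[(1S,2R)-1,2-dihydroxy-3-methylbut-3-en-1-yl]-2,4-difluorophenyl}ethan-1-one
Conditions: Ti(OiPr)4 (1.5 equiv), CH2Cl2, rt; aqueous tartaric acid
Reagents that add atoms: none
Why: Hydroxyl-directed epoxide-to-allylic-alcohol isomerisation: the secondary hydroxyl binds titanium, the chelated Lewis acid weakens the tertiary C–O bond of the oxirane and a methyl proton is lost to unveil the isopropenyl carbinol; the C–O bond at C2 is not broken, so configuration is retained (the descriptor changes from S to R only through the priority rules).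

Step 5
Reactants: 6 1-{5-[(1S,2R)-1,2-dihydroxy-3-methylbut-3-en-1-yl]-2,4-difluorophenyl}ethan-1-one
Product: 8 1-[(2R,3S)-3-hydroxy-6-[(4-methoxyphenyl)methoxy]-2-(prop-1-en-2-yl)-2,3-dihydro-1-benzofuran-5-yl]ethan-1-one, via fluoro alcohol 7 (not isolated)
Conditions: NaH (2.2 equiv), THF–DMF, 0 °C to rt; then 4-MeOC6H4CH2ONa (from the alcohol and NaH, 3 equiv each), DMF, 50 °C
Reagents that add atoms: 4-methoxybenzyl alcohol, COc1ccc(CO)cc1
Why: Deprotonation gives rapidly exchanging alkoxides, and the C2 alkoxide adds to C7a, the fluorine-bearing carbon para to the C5 acetyl group, to form a Meisenheimer anion delocalised onto the acetyl oxygen; loss of fluoride forms the O1–C7a bond (intramolecular SNAr). The closest known reaction types are the etherification of 4-fluoroacetophenones by alkoxides and the intramolecular O-arylation of 2-(2-fluoroaryl)ethanols to 2,3-dihydrobenzofurans. The dihydrofuran ring closes in the 5-exo-trig mode at the ipso carbon. No stereocentre is created: the C–O bonds at C2 and C3 are not touched, so the anti-(1S,2R) diol is carried over as the trans-(2R,3S) ring. The step needs oxygen selectivity (the C3 alkoxide could only form a four-membered ring), site selectivity (only the C7a fluoride is ortho to the side chain) and intra- over intermolecular attack (the external alkoxide is added only after ring closure). In the second stage the C6 fluoride, ortho to the acetyl group, is displaced by sodium 4-methoxybenzyl oxide in a second SNAr that installs the protected C6 oxygen.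

Step 6
Reactants: 9 but-2-yn-1-ol
Product: 10 (2Z)-2-(tributylstannyl)but-2-en-1-ol
Conditions: Bu3SnH (1.1 equiv), [Cp*RuCl]4 (1.5 mol%), CH2Cl2, rt
Reagents that add atoms: tributyltin hydride, CCCC[SnH](CCCC)CCCC
Why: Ruthenium-catalysed hydroxyl-directed trans-hydrostannation: hydrogen bonding of the propargylic OH to the chloride ligand should place tin on the proximal carbon, and anti addition of H and Sn fixes tin cis to the methyl group.

Step 7
Reactants: 10 (2Z)-2-(tributylstannyl)but-2-en-1-ol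
Product: 12 (2Z)-2-(hydroxymethyl)but-2-enoic acid, via dilithio species 11 (not isolated)
Conditions: MeLi (2.2 equiv), THF, −78 to 0 °C; CO2, −78 °C; 1 M HCl
Reagents that add atoms: carbon dioxide, O=C=O
Why: Deprotonation and tin–lithium exchange give a chelated alkenyllithium that is configurationally stable at low temperature; carboxylation with retention puts CO2H where tin was, cis to the β-methyl group (angelate-type geometry).

Step 8
Reactants: 12 (2Z)-2-(hydroxymethyl)but-2-enoic acid
Product: 13 (2Z)-2-[(acetyloxy)methyl]but-2-enoic acid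
Conditions: Ac2O, pyridine, CH2Cl2, 0 °C to rt
Reagents that add atoms: acetic anhydride, CC(=O)OC(C)=O
Why: O-acetylation of the primary allylic alcohol by acyl transfer; the alkene is not involved, so the (Z)-geometry should be kept.

Step 9
Reactants: 8 1-[(2R,3S)-3-hydroxy-6-[(4-methoxyphenyl)methoxy]-2-(prop-1-en-2-yl)-2,3-dihydro-1-benzofuran-5-yl]ethan-1-one; 13 (2Z)-2-[(acetyloxy)methyl]but-2-enoic acid
Product: 15 (2R,3S)-5-acetyl-6-[(4-methoxyphenyl)methoxy]-2-(prop-1-en-2-yl)-2,3-dihydro-1-benzofuran-3-yl (2Z)-2-[(acetyloxy)methyl]but-2-enoate, via mixed anhydride 14 (not isolated)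
Conditions: 2,4,6-Cl3C6H2COCl, Et3N, toluene, rt; then 8, DMAP, rt
Reagents that add atoms: none
Why: Yamaguchi esterification, the standard method for angelate-type acids and hindered secondary alcohols: acyl transfer occurs at the carboxyl carbon, so the C3–O bond is kept (retention, trans ester), and the mild temperature should preserve the (Z)-alkene.

Step 10
Reactants: 15 (2R,3S)-5-acetyl-6-[(4-methoxyphenyl)methoxy]-2-(prop-1-en-2-yl)-2,3-dihydro-1-benzofuran-3-yl (2Z)-2-[(acetyloxy)methyl]but-2-enoate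
Product: 16 (2R,3S)-5-acetyl-6-hydroxy-2-(prop-1-en-2-yl)-2,3-dihydro-1-benzofuran-3-yl (2Z)-2-[(acetyloxy)methyl]but-2-enoate
Conditions: DDQ, CH2Cl2–pH 7 phosphate buffer, 0 °C to rt
Reagents that add atoms: none
Why: Oxidative cleavage of the 4-methoxybenzyl ether: hydride abstraction from the electron-rich benzylic CH2 and hydrolysis of the oxocarbenium ion free the phenol under neutral conditions that should leave both esters, both alkenes and the benzylic C3–O bond intact.

Compound list
1 | 1-(5-bromo-2,4-difluorophenyl)ethan-1-one | CC(=O)c1cc(Br)c(F)cc1F | starting material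
2 | 2-methylbut-3-en-2-ol | C=CC(C)(C)O | starting material
3 | (E)-1-[2,4-difluoro-5-(3-hydroxy-3-methylbut-1-en-1-yl)phenyl]ethan-1-one | CC(=O)c1cc(/C=C/C(C)(C)O)c(F)cc1F | intermediate
4 | 1-{2,4-difluoro-5-[(2S,3R)-3-(2-hydroxypropan-2-yl)oxiran-2-yl]phenyl}ethan-1-one | CC(C)(O)[C@@H]1O[C@H]1c1cc(C(C)=O)c(F)cc1F | intermediate
5 | 1-{5-[(S)-[(2S)-3,3-dimethyloxiran-2-yl](hydroxy)methyl]-2,4-difluorophenyl}ethan-1-one | CC1(C)O[C@H]1[C@@H](O)c1cc(C(C)=O)c(F)cc1F | intermediate
6 | 1-{5-[(1S,2R)-1,2-dihydroxy-3-methylbut-3-en-1-yl]-2,4-difluorophenyl}ethan-1-one | C=C(C)[C@@H](O)[C@@H](O)c1cc(C(C)=O)c(F)cc1F | intermediate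
7 | 1-[(2R,3S)-6-fluoro-3-hydroxy-2-(prop-1-en-2-yl)-2,3-dihydro-1-benzofuran-5-yl]ethan-1-one (formed in the flask) | C=C(C)[C@H]1Oc2cc(F)c(C(C)=O)cc2[C@@H]1O | intermediate
8 | 1-[(2R,3S)-3-hydroxy-6-[(4-methoxyphenyl)methoxy]-2-(prop-1-en-2-yl)-2,3-dihydro-1-benzofuran-5-yl]ethan-1-one | C=C(C)[C@H]1Oc2cc(OCc3ccc(OC)cc3)c(C(C)=O)cc2[C@@H]1O | intermediate
9 | but-2-yn-1-ol | CC#CCO | starting material
10 | (2Z)-2-(tributylstannyl)but-2-en-1-ol | C/C=C(\[Sn](CCCC)(CCCC)CCCC)CO | intermediate
11 | dilithium salt of (2E)-2-lithiobut-2-en-1-olate (formed in the flask) | C/C=C(\[Li])CO[Li] | intermediate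
12 | (2Z)-2-(hydroxymethyl)but-2-enoic acid | C/C=C(\C(=O)O)CO | intermediate
13 | (2Z)-2-[(acetyloxy)methyl]but-2-enoic acid | C/C=C(\C(=O)O)COC(C)=O | intermediate
14 | (2Z)-2-[(acetyloxy)methyl]but-2-enoic 2,4,6-trichlorobenzoic anhydride (formed in the flask) | C/C=C(\C(=O)OC(=O)c1c(Cl)cc(Cl)cc1Cl)COC(C)=O | intermediate
15 | (2R,3S)-5-acetyl-6-[(4-methoxyphenyl)methoxy]-2-(prop-1-en-2-yl)-2,3-dihydro-1-benzofuran-3-yl (2Z)-2-[(acetyloxy)methyl]but-2-enoate | C=C(C)[C@H]1Oc2cc(OCc3ccc(OC)cc3)c(C(C)=O)cc2[C@@H]1OC(=O)/C(=C\C)COC(C)=O | intermediate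
16 | (2R,3S)-5-acetyl-6-hydroxy-2-(prop-1-en-2-yl)-2,3-dihydro-1-benzofuran-3-yl (2Z)-2-[(acetyloxy)methyl]but-2-enoate | C=C(C)[C@H]1Oc2cc(O)c(C(C)=O)cc2[C@@H]1OC(=O)/C(=C\C)COC(C)=O | target

Total step count: 10
Longest linear sequence: 7 steps (steps 1, 2, 3, 4, 5, 9, 10)

Steps most likely to fail

1. Step 5 (key step). Enolisation of the acetyl group by the alkoxide base may slow both fluoride displacements. In the second stage the intermolecular displacement at C6 may stall, or the C3 alkoxide of one molecule may arylate another. The fallback sets out from 6 and separates the two C–O bond formations. Only the ring closure is run (NaH, THF, 0 °C) and the fluoro alcohol 7 is isolated. Compound 7 is then treated with 2-(methylsulfonyl)ethanol and NaH in DMF, a hydroxide surrogate: the aryl ether 1-[(2R,3S)-3-hydroxy-6-[2-(methylsulfonyl)ethoxy]-2-(prop-1-en-2-yl)-2,3-dihydro-1-benzofuran-5-yl]ethan-1-one F1 should form and fragment in the same flask by β-elimination to the phenol 1-[(2R,3S)-3,6-dihydroxy-2-(prop-1-en-2-yl)-2,3-dihydro-1-benzofuran-5-yl]ethan-1-one F2. Phenol-selective alkylation (4-methoxybenzyl chloride, K2CO3, DMF) returns to the route at 8.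

2. Step 9. During acyl transfer the nucleophilic catalyst may add to the enoate, which would cause (Z)-to-(E) isomerisation or SN2′ loss of the allylic acetate. The fallback sets out from 12 and 8 and carries the side chain without an allylic leaving group. Silylation of 12 (TBSCl, imidazole, DMF) should give the bis-silyl compound tert-butyldimethylsilyl (2Z)-2-{[(tert-butyldimethylsilyl)oxy]methyl}but-2-enoate F3. Selective cleavage of the silyl ester (K2CO3, MeOH–H2O) gives (2Z)-2-{[(tert-butyldimethylsilyl)oxy]methyl}but-2-enoic acid F4. Activation as before gives the mixed anhydride (2Z)-2-{[(tert-butyldimethylsilyl)oxy]methyl}but-2-enoic 2,4,6-trichlorobenzoic anhydride F5, which acylates 8 to the silyl-protected ester (2R,3S)-5-acetyl-6-[(4-methoxyphenyl)methoxy]-2-(prop-1-en-2-yl)-2,3-dihydro-1-benzofuran-3-yl (2Z)-2-{[(tert-butyldimethylsilyl)oxy]methyl}but-2-enoate F6. Desilylation (HF·pyridine, THF, 0 °C) gives the hydroxymethyl ester (2R,3S)-5-acetyl-6-[(4-methoxyphenyl)methoxy]-2-(prop-1-en-2-yl)-2,3-dihydro-1-benzofuran-3-yl (2Z)-2-(hydroxymethyl)but-2-enoate F7, and acetylation (Ac2O, pyridine) returns to the route at 15.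

3. Step 3. The Payne equilibrium may stay incomplete, and the liberated benzylic alkoxide may displace a fluoride of a second molecule. The fallback sets out from 4 and traps the rearranged alkoxide as it forms (NaH, THF, 0 °C, then TBSCl; the secondary alkoxide silylates far faster than the tertiary one). This should give the silyl ether 1-{5-[(S)-[(tert-butyldimethylsilyl)oxy][(2S)-3,3-dimethyloxiran-2-yl]methyl]-2,4-difluorophenyl}ethan-1-one F8. Silyl-triflate-mediated epoxide opening (TMSOTf, 2,6-lutidine, CH2Cl2, −78 °C, then DBU) then gives the bis-silyl ether 1-{5-[(1S,2R)-1-[(tert-butyldimethylsilyl)oxy]-3-methyl-2-[(trimethylsilyl)oxy]but-3-en-1-yl]-2,4-difluorophenyl}ethan-1-one F9 with the C2–O bond retained. Global desilylation (HF·pyridine, THF) returns to the route at 6, bypassing step 4.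

Further compounds
F1 | step 5 | 1-[(2R,3S)-3-hydroxy-6-[2-(methylsulfonyl)ethoxy]-2-(prop-1-en-2-yl)-2,3-dihydro-1-benzofuran-5-yl]ethan-1-one | C=C(C)[C@H]1Oc2cc(OCCS(C)(=O)=O)c(C(C)=O)cc2[C@@H]1O
F2 | step 5 | 1-[(2R,3S)-3,6-dihydroxy-2-(prop-1-en-2-yl)-2,3-dihydro-1-benzofuran-5-yl]ethan-1-one | C=C(C)[C@H]1Oc2cc(O)c(C(C)=O)cc2[C@@H]1O
F3 | step 9 | tert-butyldimethylsilyl (2Z)-2-{[(tert-butyldimethylsilyl)oxy]methyl}but-2-enoate | C/C=C(\C(=O)O[Si](C)(C)C(C)(C)C)CO[Si](C)(C)C(C)(C)C
F4 | step 9 | (2Z)-2-{[(tert-butyldimethylsilyl)oxy]methyl}but-2-enoic acid | C/C=C(\C(=O)O)CO[Si](C)(C)C(C)(C)C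
F5 | step 9 | (2Z)-2-{[(tert-butyldimethylsilyl)oxy]methyl}but-2-enoic 2,4,6-trichlorobenzoic anhydride | C/C=C(\C(=O)OC(=O)c1c(Cl)cc(Cl)cc1Cl)CO[Si](C)(C)C(C)(C)C
F6 | step 9 | (2R,3S)-5-acetyl-6-[(4-methoxyphenyl)methoxy]-2-(prop-1-en-2-yl)-2,3-dihydro-1-benzofuran-3-yl (2Z)-2-{[(tert-butyldimethylsilyl)oxy]methyl}but-2-enoate | C=C(C)[C@H]1Oc2cc(OCc3ccc(OC)cc3)c(C(C)=O)cc2[C@@H]1OC(=O)/C(=C\C)CO[Si](C)(C)C(C)(C)C
F7 | step 9 | (2R,3S)-5-acetyl-6-[(4-methoxyphenyl)methoxy]-2-(prop-1-en-2-yl)-2,3-dihydro-1-benzofuran-3-yl (2Z)-2-(hydroxymethyl)but-2-enoate | C=C(C)[C@H]1Oc2cc(OCc3ccc(OC)cc3)c(C(C)=O)cc2[C@@H]1OC(=O)/C(=C\C)CO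
F8 | step 3 | 1-{5-[(S)-[(tert-butyldimethylsilyl)oxy][(2S)-3,3-dimethyloxiran-2-yl]methyl]-2,4-difluorophenyl}ethan-1-one | CC1(C)O[C@H]1[C@@H](O[Si](C)(C)C(C)(C)C)c1cc(C(C)=O)c(F)cc1F
F9 | step 3 | 1-{5-[(1S,2R)-1-[(tert-butyldimethylsilyl)oxy]-3-methyl-2-[(trimethylsilyl)oxy]but-3-en-1-yl]-2,4-difluorophenyl}ethan-1-one | C=C(C)[C@@H](O[Si](C)(C)C)[C@@H](O[Si](C)(C)C(C)(C)C)c1cc(C(C)=O)c(F)cc1F
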